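**Plan**
- Retrosynthetic cuts, last bonds first: (i) the O–benzyl bond and the side-chain C=C (hydrogenation); (ii) C5–CH= (Heck); (iii) CH2–OH, traced back to CH2–SiMe2Ph (Fleming–Tamao); (iv) O1–C7a and C2–C3 of the dihydrofuran ring together. This leaves O-benzylsyringaldehyde and a 2-arylethylsilane that carries an enantiopure p-tolylsulfinyl group on C7a.
- Enabling feature: C3 is a benzylic carbon on C3a, and C7a is the benzene-ring carbon directly ortho to it. One substituent on C7a can therefore acidify and chelate C3–Li, pass its chirality to C3 and C2, and then act as the leaving group when the new alkoxide oxygen, placed for a five-membered closure, attacks C7a.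
- Forward order: the benzene ring is bought as 2-methoxy-6-methylaniline. Br goes to C5, then I and S(O)Tol to C7a, and the C3 methyl group is extended by CH2SiMe2Ph. A one-flask annulation with the aldehyde closes the only new ring, followed by unmasking, Heck chain attachment and hydrogenation.
- Stereochemistry: the sulfur centre comes from (−)-menthyl (S)-p-toluenesulfinate with inversion at S. C3 is set by 1,4-induction from sulfur in the chelated benzyllithium, and C2 in the same lithium-bound transition state (trans). The auxiliary is expelled in the ring closure itself.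

Key step: step 7

Assumption: the sense of induction (S at sulfur gives the C3 configuration of the target) follows from the chelate model given under step 7; should it prove opposite, the mirror-image sulfinate from (+)-menthol is used and nothing else changes.

Step 1
Reactants: 1 2-methoxy-6-methylaniline
Product: 2 4-bromo-2-methoxy-6-methylaniline
Conditions: NBS, MeCN, 0 °C, dark
Reagents that add atoms: N-bromosuccinimide, O=C1CCC(=O)N1Br
Why: Electrophilic aromatic bromination; both ortho positions of the strongly activating NH2 group are blocked (OMe, CH3), so bromine should enter only para, at the carbon that becomes C5.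

Step 2
Reactants: 2 4-bromo-2-methoxy-6-methylaniline
Product: 4 5-bromo-2-iodo-1-methoxy-3-methylbenzene, via diazonium chloride 3 (not isolated)
Conditions: NaNO2, aq HCl, 0 °C; then KI, 0 °C → rt
Reagents that add atoms: potassium iodide, [K+].[I-]; sodium nitrite (second nitrogen of 3 only), [Na+].[O-]N=O; hydrogen chloride (chloride of 3 only), Cl
Why: Sandmeyer-type diazotisation–iodination replaces NH2 by iodine at the future C7a and gives a C–I/C–Br pair that can be addressed one after the other.

Step 3
Reactants: 4 5-bromo-2-iodo-1-methoxy-3-methylbenzene; 5 (1R,2S,5R)-menthyl (S)-4-methylbenzenesulfinate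
Product: 7 (S)-5-bromo-1-methoxy-3-methyl-2-(4-methylbenzenesulfinyl)benzene, via aryl Grignard 6 (not isolated)
Conditions: i-PrMgCl·LiCl, THF, −20 °C; then added to 5, THF, −40 → 0 °C
Reagents that add atoms: isopropylmagnesium chloride (MgCl of 6 only), CC(C)[Mg]Cl
Why: Iodine–magnesium exchange is much faster at C–I (helped by the ortho OMe) than at C–Br, and the Andersen sulfoxide synthesis replaces menthoxide at sulfur with inversion, which sets the (S)-sulfur stereocentre.

Step 4
Reactants: 8 (chloromethyl)dimethyl(phenyl)silane
Product: 9 (iodomethyl)dimethyl(phenyl)silane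
Conditions: NaI, acetone, reflux
Reagents that add atoms: sodium iodide, [Na+].[I-]
Why: Finkelstein exchange, driven by precipitation of NaCl, gives the more reactive SN2 partner.

Step 5
Reactants: 7 (S)-5-bromo-1-methoxy-3-methyl-2-(4-methylbenzenesulfinyl)benzene; 9 (iodomethyl)dimethyl(phenyl)silane
Product: 11 (S)-{2-[5-bromo-3-methoxy-2-(4-methylbenzenesulfinyl)phenyl]ethyl}dimethyl(phenyl)silane, via primary benzyllithium 10 (not isolated)
Conditions: LDA, THF, −78 °C; then 9, −78 → −40 °C
Reagents that add atoms: lithium diisopropylamide (Li of 10 only), [Li]N(C(C)C)C(C)C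
Why: Sulfinyl-directed lateral lithiation followed by SN2 alkylation is a known reaction of ortho-sulfinylbenzyl carbanions; the CH2SiMe2Ph arm is a masked CH2OH that, unlike a β-alkoxy group, can neither be eliminated from the later carbanion nor compete as a nucleophile for C7a.

Step 6
Reactants: 12 syringaldehyde (4-hydroxy-3,5-dimethoxybenzaldehyde)
Product: 13 4-(benzyloxy)-3,5-dimethoxybenzaldehyde
Conditions: BnBr, K2CO3, DMF, rt
Reagents that add atoms: benzyl bromide, BrCc1ccccc1
Why: Williamson etherification masks the acidic phenol with a group that survives carbanions and alkoxides and is removed in the final hydrogenation.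

Step 7
Reactants: 11 (S)-{2-[5-bromo-3-methoxy-2-(4-methylbenzenesulfinyl)phenyl]ethyl}dimethyl(phenyl)silane; 13 4-(benzyloxy)-3,5-dimethoxybenzaldehyde
Product: 16 trans-(2S,3S)-2-[4-(benzyloxy)-3,5-dimethoxyphenyl]-5-bromo-3-{[dimethyl(phenyl)silyl]methyl}-7-methoxy-2,3-dihydro-1-benzofuran, via chelated benzyllithium 14 (not isolated), via lithium alkoxide 15 (not isolated)
Conditions: LDA, THF, −78 °C; 13, −78 °C; DMPU, −78 → 40 °C; MeI quench
Reagents that add atoms: lithium diisopropylamide (Li of 14 and 15 only), [Li]N(C(C)C)C(C)C
Why: Proposed new method: LDA removes the C3–H that the ortho sulfinyl group acidifies and directs, the S–O···Li chelated benzyllithium 14 adds to the lithium-bound aldehyde 13 (C2–C3 bond), and on warming the alkoxide 15 attacks the sulfinyl-bearing C7a ipso, by addition–elimination or by ligand coupling through an O–S sulfurane, and expels p-toluenesulfenate (O1–C7a bond), which MeI caps. The closest known reaction types are the one-flask addition/ipso-substitution of ortho-sulfinylbenzyl carbanions with imines, which gives indolines with loss of the sulfinyl group, and the exchange of the sulfinyl group of unactivated aryl sulfoxides for alkoxide; the aldehyde/alkoxide version that closes a 2,3-dihydrobenzofuran is the untested extension. The one ring closes 5-exo-trig at C7a (the C7a=C7 π bond takes up the charge, shared with C5, where Br helps inductively, and C3a), and the closure is driven by release of the strain of the di-ortho-substituted sulfoxide. C3 is controlled by the sulfur stereocentre: with the sulfur lone pair turned towards the C7 methoxy group the S–O bond holds lithium on one face of the carbanion, the tolyl group covers the other, the CH2Si arm points away from sulfur, and the aldehyde enters on the lithium face with retention. C2 is controlled in the same transition state, in which the aldehyde oxygen sits on lithium and its aryl group takes the open sector between C3–H and the CH2Si arm, the arrangement that maps onto the trans ring. The step needs deprotonation at C3 in preference to C6–H, tolyl CH3 and SiCH2 (secured by coordination of LDA to the S–O group next to C3) and attack of the alkoxide on C7a in preference to silicon (secured by the five-membered geometry, by a tetraorganosilane without leaving group and by sulfenate as the only good nucleofuge).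

Step 8
Reactants: 16 trans-(2S,3S)-2-[4-(benzyloxy)-3,5-dimethoxyphenyl]-5-bromo-3-{[dimethyl(phenyl)silyl]methyl}-7-methoxy-2,3-dihydro-1-benzofuran
Product: 18 [(2S,3R)-2-[4-(benzyloxy)-3,5-dimethoxyphenyl]-5-bromo-7-methoxy-2,3-dihydro-1-benzofuran-3-yl]methanol, via fluorosilane 17 (not isolated)
Conditions: HBF4·OEt2, CH2Cl2, 0 °C; then H2O2 (30% aq), KF, KHCO3, THF/MeOH, rt
Reagents that add atoms: hydrogen peroxide, OO; tetrafluoroboric acid (fluorine of 17 only), [H+].F[B-](F)(F)F
Why: Fleming–Tamao oxidation, in which ipso-protonation of the phenyl–silicon bond gives the fluorosilane and its CH2–Si bond then migrates to peroxide oxygen; neither stereocentre reacts, and reversible acid ionisation at C2 can only lead to the more stable trans ring.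

Step 9
Reactants: 18 [(2S,3R)-2-[4-(benzyloxy)-3,5-dimethoxyphenyl]-5-bromo-7-methoxy-2,3-dihydro-1-benzofuran-3-yl]methanol; 19 methyl acrylate
Product: 20 methyl (E)-3-[(2S,3R)-2-[4-(benzyloxy)-3,5-dimethoxyphenyl]-3-(hydroxymethyl)-7-methoxy-2,3-dihydro-1-benzofuran-5-yl]prop-2-enoate
Conditions: Pd(OAc)2 (cat.), P(o-tol)3, Et3N, DMF, 100 °C
Reagents that add atoms: none
Why: Mizoroki–Heck β-arylation of the acrylate by the aryl bromide (E-selective through syn insertion and syn β-hydride elimination) tolerates the free primary alcohol and the benzyl ether.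

Step 10
Reactants: 20 methyl (E)-3-[(2S,3R)-2-[4-(benzyloxy)-3,5-dimethoxyphenyl]-3-(hydroxymethyl)-7-methoxy-2,3-dihydro-1-benzofuran-5-yl]prop-2-enoate
Product: 21 methyl 3-[(2S,3R)-2-(4-hydroxy-3,5-dimethoxyphenyl)-3-(hydroxymethyl)-7-methoxy-2,3-dihydro-1-benzofuran-5-yl]propanoate
Conditions: H2 (1 atm), 10% Pd/C, EtOAc/MeOH, rt
Reagents that add atoms: none
Why: Heterogeneous hydrogenation saturates the cinnamate C=C and hydrogenolyses the O-benzyl ether in one operation, under mild conditions that the ring C2–O bond of 2-aryl-2,3-dihydrobenzofurans is expected to survive.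

**Compound list**
1 | 2-methoxy-6-methylaniline | COc1cccc(C)c1N | starting material
2 | 4-bromo-2-methoxy-6-methylaniline | COc1cc(Br)cc(C)c1N | intermediate
3 | 4-bromo-2-methoxy-6-methylbenzenediazonium chloride | COc1cc(Br)cc(C)c1[N+]#N.[Cl-] | intermediate
4 | 5-bromo-2-iodo-1-methoxy-3-methylbenzene | COc1cc(Br)cc(C)c1I | intermediate
5 | (1R,2S,5R)-menthyl (S)-4-methylbenzenesulfinate | C[C@@H]1CC[C@H]([C@@H](C1)O[S@](=O)c1ccc(C)cc1)C(C)C | starting material
6 | (4-bromo-2-methoxy-6-methylphenyl)magnesium chloride | COc1cc(Br)cc(C)c1[Mg]Cl | intermediate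
7 | (S)-5-bromo-1-methoxy-3-methyl-2-(4-methylbenzenesulfinyl)benzene | Cc1ccc(cc1)[S@](=O)c1c(C)cc(Br)cc1OC | intermediate
8 | (chloromethyl)dimethyl(phenyl)silane | ClC[Si](C)(C)c1ccccc1 | starting material
9 | (iodomethyl)dimethyl(phenyl)silane | IC[Si](C)(C)c1ccccc1 | intermediate
10 | primary benzyllithium of 7 (Li on the former CH3 carbon, S at sulfur) | Cc1ccc(cc1)[S@](=O)c1c(C[Li])cc(Br)cc1OC | intermediate
11 | (S)-{2-[5-bromo-3-methoxy-2-(4-methylbenzenesulfinyl)phenyl]ethyl}dimethyl(phenyl)silane | Cc1ccc(cc1)[S@](=O)c1c(CC[Si](C)(C)c2ccccc2)cc(Br)cc1OC | intermediate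
12 | syringaldehyde (4-hydroxy-3,5-dimethoxybenzaldehyde) | COc1cc(C=O)cc(OC)c1O | starting material
13 | 4-(benzyloxy)-3,5-dimethoxybenzaldehyde | COc1cc(C=O)cc(OC)c1OCc1ccccc1 | intermediate
14 | S–O chelated secondary benzyllithium of 11 (Li on the face later taken by C2) | Cc1ccc(cc1)[S@](=O)c1c([C@H](C[Si](C)(C)c2ccccc2)[Li])cc(Br)cc1OC | intermediate
15 | lithium (1S,2S)-alkoxide from 14 and 13 (sulfinyl group still on C7a) | Cc1ccc(cc1)[S@](=O)c1c([C@H](C[Si](C)(C)c2ccccc2)[C@H](O[Li])c2cc(OC)c(OCc3ccccc3)c(OC)c2)cc(Br)cc1OC | intermediate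
16 | trans-(2S,3S)-2-[4-(benzyloxy)-3,5-dimethoxyphenyl]-5-bromo-3-{[dimethyl(phenyl)silyl]methyl}-7-methoxy-2,3-dihydro-1-benzofuran (3S only because Si outranks O in the CIP order; same spatial arrangement as 3R in 18–21) | Brc1cc(OC)c2c(c1)[C@H](C[Si](C)(C)c1ccccc1)[C@@H](c1cc(OC)c(OCc3ccccc3)c(OC)c1)O2 | intermediate
17 | trans-(2S,3S)-2-[4-(benzyloxy)-3,5-dimethoxyphenyl]-5-bromo-3-{[fluoro(dimethyl)silyl]methyl}-7-methoxy-2,3-dihydro-1-benzofuran | Brc1cc(OC)c2c(c1)[C@H](C[Si](C)(C)F)[C@@H](c1cc(OC)c(OCc3ccccc3)c(OC)c1)O2 | intermediate
18 | [(2S,3R)-2-[4-(benzyloxy)-3,5-dimethoxyphenyl]-5-bromo-7-methoxy-2,3-dihydro-1-benzofuran-3-yl]methanol | Brc1cc(OC)c2c(c1)[C@H](CO)[C@@H](c1cc(OC)c(OCc3ccccc3)c(OC)c1)O2 | intermediate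
19 | methyl acrylate | C=CC(=O)OC | starting material
20 | methyl (E)-3-[(2S,3R)-2-[4-(benzyloxy)-3,5-dimethoxyphenyl]-3-(hydroxymethyl)-7-methoxy-2,3-dihydro-1-benzofuran-5-yl]prop-2-enoate | COC(=O)/C=C/c1cc(OC)c2c(c1)[C@H](CO)[C@@H](c1cc(OC)c(OCc3ccccc3)c(OC)c1)O2 | intermediate
21 | methyl 3-[(2S,3R)-2-(4-hydroxy-3,5-dimethoxyphenyl)-3-(hydroxymethyl)-7-methoxy-2,3-dihydro-1-benzofuran-5-yl]propanoate | COC(=O)CCc1cc(OC)c2c(c1)[C@H](CO)[C@@H](c1cc(OC)c(O)c(OC)c1)O2 | target

Total steps: 10. Longest linear sequence: 8 (steps 1, 2, 3, 5, 7, 8, 9, 10).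

**Steps most likely to fail**

Step 7 (new method). Four processes may defeat it:
- The lithium alkoxide may fail to displace the sulfinyl group on an arene without a strong acceptor.
- The alkoxide may revert to carbanion and aldehyde.
- LDA may metalate C6–H between Br and OMe.
- The aldehyde faces may be poorly differentiated.

The fallback uses known chemistry only. It sets out from 11 and 13 and comes back at 16. Only the addition is run (LDA, THF, −78 °C, cold quench), which is a documented reaction of ortho-sulfinylbenzyl carbanions with aldehydes. It gives the sulfinyl carbinol F1, which can be freed of any carbinol epimer by chromatography. After deprotonation of the OH group with MeMgCl, sulfoxide–magnesium exchange is carried out with i-PrMgCl·LiCl at −50 °C. This exchange is far faster than Br/Mg exchange on such an electron-rich bromide. An iodine quench then gives the iodo carbinol F2. An intramolecular Ullmann etherification (CuI, 1,10-phenanthroline, Cs2CO3, toluene, 110 °C) at the C–I bond, with retention at C2, then gives 16.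

Step 8. The strong acid needed for ipso-protonation of the phenylsilane may ionise the C2–O1 bond irreversibly (oligomerisation) or remove the hindered benzyl ether, which would expose the phenol to peroxide. The fallback sets out from 16 and comes back at 18 without a new isolated compound. Silicon is activated by a nucleophile instead of attacking the phenyl ring with an electrophile. This is the basic variant of the Fleming–Tamao oxidation (t-BuOOH, KH, NMP; then TBAF, 70 °C). The tert-butylperoxide anion adds to silicon, and first the phenyl and then the CH2 group shift from silicon to oxygen. The medium contains no base strong enough to harm the aryl bromide.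

Step 10. Hydrogenolytic opening of the benzylic C2–O1 bond may compete with debenzylation. The fallback sets out from 20 and comes back at 21, and it separates the two tasks without hydrogen on palladium. Conjugate reduction of the cinnamate with nickel boride (NiCl2·6H2O, NaBH4, MeOH, 0 °C) gives the saturated benzyl ether F3. The aryl benzyl ether is then cleaved with BCl3 and pentamethylbenzene as cation scavenger (CH2Cl2, −78 °C) to give 21.

**Further compounds**
F1 | step 7 | (1S,2S)-1-[4-(benzyloxy)-3,5-dimethoxyphenyl]-2-{5-bromo-3-methoxy-2-[(S)-4-methylbenzenesulfinyl]phenyl}-3-[dimethyl(phenyl)silyl]propan-1-ol | Cc1ccc(cc1)[S@](=O)c1c([C@H](C[Si](C)(C)c2ccccc2)[C@H](O)c2cc(OC)c(OCc3ccccc3)c(OC)c2)cc(Br)cc1OC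
F2 | step 7 | (1S,2S)-1-[4-(benzyloxy)-3,5-dimethoxyphenyl]-2-(5-bromo-2-iodo-3-methoxyphenyl)-3-[dimethyl(phenyl)silyl]propan-1-ol | COc1cc(Br)cc([C@H](C[Si](C)(C)c2ccccc2)[C@H](O)c2cc(OC)c(OCc3ccccc3)c(OC)c2)c1I
F0 | step 8 | none | none
F3 | step 10 | methyl 3-[(2S,3R)-2-[4-(benzyloxy)-3,5-dimethoxyphenyl]-3-(hydroxymethyl)-7-methoxy-2,3-dihydro-1-benzofuran-5-yl]propanoate | COC(=O)CCc1cc(OC)c2c(c1)[C@H](CO)[C@@H](c1cc(OC)c(OCc3ccccc3)c(OC)c1)O2
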